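**Synthetic plan**

- Retrosynthesis: the 14-membered carbocycle is opened at C1–C2 to a seco 3-(bromomethyl)butenolide carrying an allyl β-keto ester; the chain is then cut at C2–C3 (Reformatsky), C13–C14 (vinylogous aldol) and C5–C6 (allyl anion alkylation).
- Enabling feature: in the α-methylene-γ-butyrolactone ring (O–C14–C1–C15–C16), C1 is β to the lactone carbonyl C16 and, through C2, β to the C3 oxygen. The exocyclic C15=C17 alkene can therefore be what is left when a leaving group departs from C17 after a C2 carbanion has added to C1, and a C3 ketone beside quaternary C4 has acidic hydrogens only on C2.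
- Forward order: C5–C6 joins geranyl bromide to the methallyl unit; the furan-derived five-membered lactone is attached at C13–C14; the two-carbon ester is added at C2–C3; the 14-membered ring is closed last at C1–C2, the same event turning the butenolide into the methylene lactone.
- Stereochemistry: C4 (S) from Sharpless epoxidation; C13 (S) and C14 (R) together from a catalyst-controlled anti vinylogous Mukaiyama aldol; C1 (R) from addition anti to the C14 substituent in the ring closure (trans lactone); C3 (S) from Corey–Bakshi–Shibata reduction.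

Key step: step 19

Remarks: cembrane numbering is used for the target and the seco intermediates (lactone C16(=O)–O–C14, carbocycle C1 to C14, methylene C17 on C15, C18 the hydroxymethyl on C4, C19 and C20 the methyls on C8 and C12). TBS = tert-butyldimethylsilyl, PMB = 4-methoxybenzyl, DABCO = 1,4-diazabicyclo[2.2.2]octane. For step 11 it is assumed that the (R,R)-bisphosphoramide directs the nucleophile to the Re face of the aldehyde; if the sense is the opposite, its enantiomer is used.

**Route**

Step 1
Reactants: 1 2-methylprop-2-en-1-ol; 2 geranyl bromide [(2E)-1-bromo-3,7-dimethylocta-2,6-diene]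
Product: 4 (5E)-6,10-dimethyl-2-methylideneundeca-5,9-dien-1-ol, via allyl dianion 3 (not isolated)
Conditions: n-BuLi (2.2 equiv), TMEDA, Et2O, 0 °C to rt; then 2, THF, −78 °C to rt
Reagents that add atoms: none
Why: Alkoxide-directed allylic lithiation of 1 gives a symmetrical 2-(oxidomethyl)allyl anion whose carbon terminus is far more nucleophilic than the alkoxide, so SN2 alkylation of the primary allylic bromide at low temperature should form the C5–C6 bond and leave the (E)-alkene of the geranyl unit untouched (allyl anion alkylation).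

Step 2
Reactants: 4 (5E)-6,10-dimethyl-2-methylideneundeca-5,9-dien-1-ol
Product: 5 [(2S)-2-[(3E)-4,8-dimethylnona-3,7-dien-1-yl]oxiran-2-yl]methanol
Conditions: Ti(OiPr)4 (10 mol %), L-(+)-diethyl tartrate (12 mol %), t-BuOOH, 4 Å MS, CH2Cl2, −20 °C
Reagents that add atoms: tert-butyl hydroperoxide CC(C)(C)OO
Why: Sharpless asymmetric epoxidation acts only on the alkene of the allylic alcohol, leaves the two trisubstituted alkenes alone, and with L-(+)-diethyl tartrate should deliver oxygen to the face that gives the (S)-2-alkylglycidol, which fixes C4.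

Step 3
Reactants: 5 [(2S)-2-[(3E)-4,8-dimethylnona-3,7-dien-1-yl]oxiran-2-yl]methanol
Product: 6 (2S,5E)-2-{[(4-methoxybenzyl)oxy]methyl}-6,10-dimethylundeca-5,9-diene-1,2-diol
Conditions: 4-methoxybenzyl alcohol (3 equiv), NaH (2.5 equiv), DMF, 0 to 60 °C
Reagents that add atoms: 4-methoxybenzyl alcohol COc1ccc(CO)cc1
Why: Alkoxide opening of the epoxide is an SN2 attack at the unsubstituted CH2 terminus (which becomes C3), and since the competing Payne rearrangement of this 2,2-disubstituted glycidol only exchanges its two CH2O arms with inversion at C4 it returns the same enantiomer, so the C4 configuration is carried through unchanged.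

Step 4
Reactants: 6 (2S,5E)-2-{[(4-methoxybenzyl)oxy]methyl}-6,10-dimethylundeca-5,9-diene-1,2-diol
Product: 7 (4R)-4-[(3E)-4,8-dimethylnona-3,7-dien-1-yl]-4-{[(4-methoxybenzyl)oxy]methyl}-2,2-dimethyl-1,3-dioxolane
Conditions: 2,2-dimethoxypropane, PPTS (cat.), CH2Cl2, rt
Reagents that add atoms: 2,2-dimethoxypropane COC(C)(C)OC
Why: Acid-catalysed transacetalisation ties the tertiary C4 hydroxyl and the primary C18 hydroxyl into a five-membered isopropylidene acetal under conditions mild enough for the PMB ether and the alkenes.

Step 5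
Reactants: 7 (4R)-4-[(3E)-4,8-dimethylnona-3,7-dien-1-yl]-4-{[(4-methoxybenzyl)oxy]methyl}-2,2-dimethyl-1,3-dioxolane
Product: 8 (2E,6E)-9-[(4R)-4-{[(4-methoxybenzyl)oxy]methyl}-2,2-dimethyl-1,3-dioxolan-4-yl]-2,6-dimethylnona-2,6-dien-1-ol
Conditions: SeO2 (0.3 equiv), t-BuOOH (3 equiv), salicylic acid (0.1 equiv), CH2Cl2, 0 °C to rt
Reagents that add atoms: selenium dioxide O=[Se]=O (transfers the oxygen); tert-butyl hydroperoxide CC(C)(C)OO (re-oxidises selenium and is the ultimate oxygen source)
Why: Selenium dioxide allylic oxidation (ene reaction then [2,3]-sigmatropic shift, Riley oxidation) is expected to hydroxylate the (E)-methyl group of the terminal isopropylidene alkene in preference to the internal alkene and without moving the double bond, and any enal formed by over-oxidation is simply the product of step 6.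

Step 6
Reactants: 8 (2E,6E)-9-[(4R)-4-{[(4-methoxybenzyl)oxy]methyl}-2,2-dimethyl-1,3-dioxolan-4-yl]-2,6-dimethylnona-2,6-dien-1-ol
Product: 9 (2E,6E)-9-[(4R)-4-{[(4-methoxybenzyl)oxy]methyl}-2,2-dimethyl-1,3-dioxolan-4-yl]-2,6-dimethylnona-2,6-dienal
Conditions: MnO2 (excess), CH2Cl2, rt
Reagents that add atoms: none
Why: Activated MnO2 oxidises allylic alcohols selectively to enals and should not touch the PMB ether, the acetal or the alkene geometry (allylic alcohol oxidation).

Step 7
Reactants: 10 furan-3-ylmethanol
Product: 13 [2-(trimethylsilyl)furan-3-yl]methanol, via dilithio alkoxide 11 (not isolated), via bis(trimethylsilyl) compound 12 (not isolated)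
Conditions: n-BuLi (2.2 equiv), THF, −78 to 0 °C; Me3SiCl (2.5 equiv), −78 °C to rt; then K2CO3, MeOH, 0 °C
Reagents that add atoms: chlorotrimethylsilane C[Si](C)(C)Cl
Why: The lithium alkoxide directs the second lithiation to the neighbouring furan C2 position (directed ortho-metalation), both lithium sites are silylated, and mild methanolysis removes only the labile O-silyl group, leaving the C-silyl group that later decides where the lactone carbonyl appears.

Step 8
Reactants: 13 [2-(trimethylsilyl)furan-3-yl]methanol
Product: 14 tert-butyldimethyl{[2-(trimethylsilyl)furan-3-yl]methoxy}silane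
Conditions: TBSCl, imidazole, DMF, rt
Reagents that add atoms: tert-butyl(chloro)dimethylsilane CC(C)(C)[Si](C)(C)Cl
Why: Silylation of a primary alcohol with a silyl chloride and imidazole is routine and gives the ether that will later become the C17 leaving-group precursor.

Step 9
Reactants: 14 tert-butyldimethyl{[2-(trimethylsilyl)furan-3-yl]methoxy}silane
Product: 16 3-{[(tert-butyldimethylsilyl)oxy]methyl}furan-2(5H)-one, via 2-(trimethylsilyloxy)furan 15 (not isolated)
Conditions: CH3CO3H (in AcOH), NaOAc, CH2Cl2, 0 °C to rt
Reagents that add atoms: peracetic acid CC(=O)OO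
Why: Buffered peracid oxidation of a 2-silylfuran proceeds by epoxidation of the silyl-bearing double bond, ring opening and a 1,2-shift of silicon from carbon to oxygen to give a 2-silyloxyfuran that is protodesilylated in the medium, so the carbonyl ends up regiospecifically on the former C–Si carbon (C16) and the conjugated butenolide results.

Step 10
Reactants: 16 3-{[(tert-butyldimethylsilyl)oxy]methyl}furan-2(5H)-one
Product: 17 tert-butyl{[3-({[tert-butyl(dimethyl)silyl]oxy}methyl)furan-2-yl]oxy}dimethylsilane
Conditions: TBSOTf, Et3N, CH2Cl2, 0 °C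
Reagents that add atoms: tert-butyldimethylsilyl trifluoromethanesulfonate CC(C)(C)[Si](C)(C)OS(=O)(=O)C(F)(F)F
Why: Soft enolisation of the butenolide at its γ-position with a silyl triflate and a tertiary amine gives the aromatic 2-silyloxyfuran, the nucleophile for the vinylogous aldol.

Step 11
Reactants: 9 (2E,6E)-9-[(4R)-4-{[(4-methoxybenzyl)oxy]methyl}-2,2-dimethyl-1,3-dioxolan-4-yl]-2,6-dimethylnona-2,6-dienal; 17 tert-butyl{[3-({[tert-butyl(dimethyl)silyl]oxy}methyl)furan-2-yl]oxy}dimethylsilane
Product: 19 anti aldol adduct (13S,14R): (5R)-3-(TBSOCH2)-5-[(1S,2E,6E)-1-hydroxy-2,6-dimethyl-9-{(4R)-2,2-dimethyl-4-(PMBOCH2)-1,3-dioxolan-4-yl}nona-2,6-dien-1-yl]furan-2(5H)-one, via trichlorosilyl ether 18 (not isolated)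
Conditions: SiCl4 (1.2 equiv), (R,R)-N,N′-bis(3,5-dimethyl-4-oxo-4,5-dihydro-3H-dinaphtho[2,1-d:1′,2′-f][1,3,2]diazaphosphepin-4-yl)-N,N′-dimethylpentane-1,5-diamine (5 mol %), i-Pr2NEt (0.2 equiv), CH2Cl2, −78 °C; aq NaHCO3/KF
Reagents that add atoms: none
Why: In this Lewis-base-activated vinylogous Mukaiyama aldol the phosphoramide-bound trichlorosilyl cation activates the enal, the silyloxyfuran attacks through its C5 position (C14) in an open transition state that favours the anti adduct, and the catalyst is expected to direct attack to the Re face of the aldehyde, which sets C13 as S and C14 as R independently of the remote C4 centre.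

Step 12
Reactants: 19 anti aldol adduct (13S,14R)
Product: 20 C13 silyl ether: 19 with the C13 hydroxyl as its TBS ether
Conditions: TBSOTf (1.2 equiv), 2,6-lutidine, CH2Cl2, −78 °C
Reagents that add atoms: tert-butyldimethylsilyl trifluoromethanesulfonate CC(C)(C)[Si](C)(C)OS(=O)(=O)C(F)(F)F
Why: A silyl triflate with the weakly basic 2,6-lutidine at low temperature silylates the hindered secondary allylic alcohol much faster than it enolises the butenolide.

Step 13
Reactants: 20 C13 silyl ether
Product: 21 C3 alcohol: 20 with CH2OPMB replaced by CH2OH [(4R)-4-(hydroxymethyl)dioxolane]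
Conditions: DDQ, CH2Cl2/pH 7 buffer, 0 °C
Reagents that add atoms: none
Why: DDQ cleaves the electron-rich 4-methoxybenzyl ether oxidatively (hydride abstraction and hydrolysis of the oxocarbenium ion) and should leave the silyl ethers, the acetal and the butenolide intact.

Step 14
Reactants: 21 C3 alcohol
Product: 22 C3 aldehyde: 21 with CH2OH oxidised to CHO [(4S)-4-formyldioxolane]
Conditions: Dess–Martin periodinane, NaHCO3, CH2Cl2, 0 °C to rt
Reagents that add atoms: none
Why: Dess–Martin oxidation of the neopentyl-type primary alcohol gives an aldehyde that has no α-hydrogen and so cannot epimerise at C4.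

Step 15
Reactants: 22 C3 aldehyde; 23 allyl bromoacetate
Product: 25 allyl β-hydroxy ester: 22 with CHO converted to CH(OH)CH2CO2CH2CH=CH2 (C3 epimers), via Reformatsky reagent 24 (not isolated)
Conditions: Zn dust (activated), THF, rt to 40 °C; aq NH4Cl
Reagents that add atoms: none
Why: The Reformatsky zinc enolate adds readily to the electrophilic α-alkoxy aldehyde to form C2–C3 but is too weakly basic to deprotonate or add to the butenolide, and the configuration of the new C3 carbinol does not matter because it is oxidised in the next step.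

Step 16
Reactants: 25 allyl β-hydroxy ester
Product: 26 allyl β-keto ester: C3 ketone of 25
Conditions: Dess–Martin periodinane, NaHCO3, CH2Cl2, 0 °C to rt
Reagents that add atoms: none
Why: Dess–Martin oxidation converts the β-hydroxy ester into the β-keto ester under buffered neutral conditions that spare the allyl ester and the butenolide.

Step 17
Reactants: 26 allyl β-keto ester
Product: 27 C17 alcohol: 26 with the primary silyl ether cleaved [3-(hydroxymethyl)butenolide]
Conditions: HF·pyridine, pyridine, THF, 0 °C
Reagents that add atoms: none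
Why: Buffered fluoride desilylation should distinguish the unhindered primary C17 silyl ether from the secondary C13 silyl ether, which is flanked by the lactone ring and a trisubstituted alkene, and the buffered medium spares the acetal.

Step 18
Reactants: 27 C17 alcohol
Product: 28 C17 bromide: 3-(bromomethyl)butenolide analogue of 27
Conditions: CBr4, PPh3, CH2Cl2, 0 °C
Reagents that add atoms: carbon tetrabromide BrC(Br)(Br)Br
Why: Appel bromination converts the primary allylic alcohol into the bromide by SN2 under neutral conditions that do not enolise the β-keto ester.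

Step 19
Reactants: 28 C17 bromide
Product: 30 14-membered trans-fused α-methylene-γ-butyrolactone β-keto ester (1R,4S,13S,14R; C2 epimers; C3 ketone; allyl ester on C2; C13 OTBS; C4/C18 acetonide; 7E,11E), via DABCO ammonium salt 29 (not isolated)
Conditions: DABCO (1.05 equiv), MeCN, 0 °C; then slow addition (syringe pump) to Cs2CO3 (3 equiv), MeCN, 0 °C to rt, final concentration 1 mM; AcOH quench
Reagents that add atoms: none
Why: Proposed new method: DABCO displaces the primary C17 bromide to give allylic ammonium salt 29, a better Michael acceptor that is blocked at C17, and when this salt meets Cs2CO3 at high dilution the carbonate removes only the C2 proton of the β-keto ester (several pKa units more acidic than the butenolide C14–H), the C2 carbanion adds to C1, and the lactone enolate so formed expels DABCO from C17 by E1cB, which makes the closure irreversible and leaves the C15=C17 methylene. The closest known reaction type is the intermolecular SN2′ alkylation of β-dicarbonyl carbanions with DABCO salts of Morita–Baylis–Hillman 2-(bromomethyl)enoates, together with the trans-selective Michael addition of malonate-type nucleophiles to 5-substituted butenolides, and its use to close a macrocycle onto a butenolide is the new element. The 14-membered carbocycle closes in a 14-exo-trig mode, the C1=C15 bond lying outside the new ring, while the five-membered lactone is already present and is only converted from a butenolide into the α-methylene-γ-butyrolactone. C1 is set as R by attack on the butenolide face anti to the silyloxy-bearing C13 substituent on C14, which gives the trans-fused lactone, and the C2 centre forms as a mixture that is erased by decarboxylation in step 20. The step needs C–C bond formation at C1 and not at C17 (14-membered SN2′ ring against 16-membered SN2 ring), which the bulky ammonium group at C17 and the conjugate-addition pathway should secure, and it needs cyclisation to outrun oligomerisation and loss of the C13 silyloxy group through γ-deprotonation, which high dilution, the mild base, the single acidic site of the nucleophile and the conformational restriction by the two (E)-trisubstituted alkenes and the dioxolane should secure. The reaction is quenched as soon as 29 is consumed so that liberated DABCO cannot re-add at C17 and reopen the ring.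

Step 20
Reactants: 30 macrocyclic β-keto ester
Product: 32 macrocyclic C3 ketone (1R,4S,13S,14R): 30 without the allyl ester on C2, via β-keto acid 31 (not isolated)
Conditions: Pd(PPh3)4 (5 mol %), HCO2H (2.5 equiv), Et3N (3 equiv), THF, rt
Reagents that add atoms: none
Why: Zerovalent palladium ionises the allyl ester to a π-allyl complex that formate reduces to propene, and the liberated β-keto acid loses CO2 at room temperature (Tsuji decarboxylative deallylation), which removes the C2 stereocentre under conditions free of primary or secondary amines that would add to the methylene lactone.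

Step 21
Reactants: 32 macrocyclic C3 ketone
Product: 33 protected target (1R,3S,4S,13S,14R): C3 alcohol with C13 OTBS and C4/C18 acetonide
Conditions: (R)-2-methyl-CBS-oxazaborolidine [(R)-1-methyl-3,3-diphenyltetrahydro-1H,3H-pyrrolo[1,2-c][1,3,2]oxazaborole] (0.5 equiv), catecholborane (2 equiv), toluene, −78 °C; MeOH then pH 7 buffer
Reagents that add atoms: none
Why: In this Corey–Bakshi–Shibata reduction the ketone binds the (R)-oxazaborolidine through the lone pair on the side of the small C2 methylene, the fully substituted C4 being the large group, so hydride from the coordinated catecholborane should reach the face that gives the (3S)-alcohol, and catecholborane at −78 °C is not expected to reduce the lactone or hydroborate the alkenes.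

Step 22
Reactants: 33 protected target
Product: 34 target
Conditions: 48% aq HF, MeCN, 0 °C to rt
Reagents that add atoms: none
Why: Aqueous HF in acetonitrile cleaves the secondary silyl ether by fluoride attack at silicon and hydrolyses the isopropylidene acetal by acid catalysis in one operation, conditions that the methylene lactone and the allylic alcohol should tolerate.

**Compound list**

1 | 2-methylprop-2-en-1-ol | C=C(C)CO | starting material
2 | geranyl bromide | BrC/C=C(\C)CCC=C(C)C | starting material
3 | lithium 2-(lithiomethyl)prop-2-en-1-olate (allyl dianion) | [Li]CC(=C)CO[Li] | intermediate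
4 | (5E)-6,10-dimethyl-2-methylideneundeca-5,9-dien-1-ol | C=C(CO)CC/C=C(\C)CCC=C(C)C | intermediate
5 | [(2S)-2-[(3E)-4,8-dimethylnona-3,7-dien-1-yl]oxiran-2-yl]methanol | C1O[C@]1(CO)CC/C=C(\C)CCC=C(C)C | intermediate
6 | (2S,5E)-2-{[(4-methoxybenzyl)oxy]methyl}-6,10-dimethylundeca-5,9-diene-1,2-diol | COc1ccc(COC[C@@](O)(CO)CC/C=C(\C)CCC=C(C)C)cc1 | intermediate
7 | (4R)-4-[(3E)-4,8-dimethylnona-3,7-dien-1-yl]-4-{[(4-methoxybenzyl)oxy]methyl}-2,2-dimethyl-1,3-dioxolane | COc1ccc(COC[C@@]2(COC(C)(C)O2)CC/C=C(\C)CCC=C(C)C)cc1 | intermediate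
8 | (2E,6E)-9-[(4R)-4-{[(4-methoxybenzyl)oxy]methyl}-2,2-dimethyl-1,3-dioxolan-4-yl]-2,6-dimethylnona-2,6-dien-1-ol | COc1ccc(COC[C@@]2(COC(C)(C)O2)CC/C=C(\C)CC/C=C(\C)CO)cc1 | intermediate
9 | (2E,6E)-9-[(4R)-4-{[(4-methoxybenzyl)oxy]methyl}-2,2-dimethyl-1,3-dioxolan-4-yl]-2,6-dimethylnona-2,6-dienal | COc1ccc(COC[C@@]2(COC(C)(C)O2)CC/C=C(\C)CC/C=C(\C)C=O)cc1 | intermediate
10 | furan-3-ylmethanol | OCc1ccoc1 | starting material
11 | lithium (2-lithiofuran-3-yl)methanolate | [Li]OCc1ccoc1[Li] | intermediate
12 | trimethyl{3-[(trimethylsilyloxy)methyl]furan-2-yl}silane | C[Si](C)(C)OCc1ccoc1[Si](C)(C)C | intermediate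
13 | [2-(trimethylsilyl)furan-3-yl]methanol | OCc1ccoc1[Si](C)(C)C | intermediate
14 | tert-butyldimethyl{[2-(trimethylsilyl)furan-3-yl]methoxy}silane | CC(C)(C)[Si](C)(C)OCc1ccoc1[Si](C)(C)C | intermediate
15 | tert-butyldimethyl{[2-(trimethylsilyloxy)furan-3-yl]methoxy}silane | CC(C)(C)[Si](C)(C)OCc1ccoc1O[Si](C)(C)C | intermediate
16 | 3-{[(tert-butyldimethylsilyl)oxy]methyl}furan-2(5H)-one | CC(C)(C)[Si](C)(C)OCC1=CCOC1=O | intermediate
17 | tert-butyl{[3-({[tert-butyl(dimethyl)silyl]oxy}methyl)furan-2-yl]oxy}dimethylsilane | CC(C)(C)[Si](C)(C)OCc1ccoc1O[Si](C)(C)C(C)(C)C | intermediate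
18 | C13 O-trichlorosilyl ether of adduct 19 | CC(C)(C)[Si](C)(C)OCC1=C[C@H]([C@@H](O[Si](Cl)(Cl)Cl)/C(C)=C/CC/C(C)=C/CC[C@@]2(COCc3ccc(OC)cc3)COC(C)(C)O2)OC1=O | intermediate
19 | anti aldol adduct (13S,14R), C13 OH, C17 OTBS, C3 OPMB, C4/C18 acetonide | CC(C)(C)[Si](C)(C)OCC1=C[C@H]([C@@H](O)/C(C)=C/CC/C(C)=C/CC[C@@]2(COCc3ccc(OC)cc3)COC(C)(C)O2)OC1=O | intermediate
20 | C13 TBS ether of 19 | CC(C)(C)[Si](C)(C)OCC1=C[C@H]([C@@H](O[Si](C)(C)C(C)(C)C)/C(C)=C/CC/C(C)=C/CC[C@@]2(COCc3ccc(OC)cc3)COC(C)(C)O2)OC1=O | intermediate
21 | C3 primary alcohol | CC(C)(C)[Si](C)(C)OCC1=C[C@H]([C@@H](O[Si](C)(C)C(C)(C)C)/C(C)=C/CC/C(C)=C/CC[C@@]2(CO)COC(C)(C)O2)OC1=O | intermediate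
22 | C3 aldehyde | CC(C)(C)[Si](C)(C)OCC1=C[C@H]([C@@H](O[Si](C)(C)C(C)(C)C)/C(C)=C/CC/C(C)=C/CC[C@@]2(C=O)COC(C)(C)O2)OC1=O | intermediate
23 | allyl bromoacetate | BrCC(=O)OCC=C | starting material
24 | allyl (bromozincio)acetate (Reformatsky reagent) | Br[Zn]CC(=O)OCC=C | intermediate
25 | allyl β-hydroxy ester (C3 epimers) | CC(C)(C)[Si](C)(C)OCC1=C[C@H]([C@@H](O[Si](C)(C)C(C)(C)C)/C(C)=C/CC/C(C)=C/CC[C@@]2(C(O)CC(=O)OCC=C)COC(C)(C)O2)OC1=O | intermediate
26 | allyl β-keto ester | CC(C)(C)[Si](C)(C)OCC1=C[C@H]([C@@H](O[Si](C)(C)C(C)(C)C)/C(C)=C/CC/C(C)=C/CC[C@@]2(C(=O)CC(=O)OCC=C)COC(C)(C)O2)OC1=O | intermediate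
27 | C17 alcohol, 3-(hydroxymethyl)butenolide β-keto ester | OCC1=C[C@H]([C@@H](O[Si](C)(C)C(C)(C)C)/C(C)=C/CC/C(C)=C/CC[C@@]2(C(=O)CC(=O)OCC=C)COC(C)(C)O2)OC1=O | intermediate
28 | C17 bromide, seco 3-(bromomethyl)butenolide β-keto ester | BrCC1=C[C@H]([C@@H](O[Si](C)(C)C(C)(C)C)/C(C)=C/CC/C(C)=C/CC[C@@]2(C(=O)CC(=O)OCC=C)COC(C)(C)O2)OC1=O | intermediate
29 | C17 DABCO ammonium bromide | [Br-].[N+]12(CCN(CC1)CC2)CC3=C[C@H]([C@@H](O[Si](C)(C)C(C)(C)C)/C(C)=C/CC/C(C)=C/CC[C@@]4(C(=O)CC(=O)OCC=C)COC(C)(C)O4)OC3=O | intermediate
30 | 14-membered trans α-methylene lactone, C2 allyl ester (C2 epimers), C3 ketone | C=C1C(=O)O[C@@H]2[C@@H]1C(C(=O)OCC=C)C(=O)[C@@]3(COC(C)(C)O3)CC/C=C(\C)CC/C=C(\C)[C@@H]2O[Si](C)(C)C(C)(C)C | intermediate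
31 | macrocyclic β-keto acid | C=C1C(=O)O[C@@H]2[C@@H]1C(C(=O)O)C(=O)[C@@]3(COC(C)(C)O3)CC/C=C(\C)CC/C=C(\C)[C@@H]2O[Si](C)(C)C(C)(C)C | intermediate
32 | macrocyclic C3 ketone | C=C1C(=O)O[C@@H]2[C@@H]1CC(=O)[C@@]3(COC(C)(C)O3)CC/C=C(\C)CC/C=C(\C)[C@@H]2O[Si](C)(C)C(C)(C)C | intermediate
33 | protected target (C13 OTBS, C4/C18 acetonide) | C=C1C(=O)O[C@@H]2[C@@H]1C[C@H](O)[C@@]3(COC(C)(C)O3)CC/C=C(\C)CC/C=C(\C)[C@@H]2O[Si](C)(C)C(C)(C)C | intermediate
34 | target | C=C1C(=O)O[C@@H]2[C@@H]1C[C@H](O)[C@@](O)(CO)CC/C=C(\C)CC/C=C(\C)[C@@H]2O | target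

**Step count and risks**

Total step count: 22. Longest linear sequence: 18 steps (steps 1 to 6 and 11 to 22, from 1 and 2 to 34); the furan branch (steps 7 to 10) joins at step 11.

The three steps most likely to fail:

Step 19 (proposed new method). The ring closure may lose out to intermolecular alkylation, the carbanion may displace directly at C17 to give the 16-membered isomer, or the base may remove the C14 proton and trigger loss of the C13 silyloxy group. The fallback replaces the ionic closure by an ester-tethered pericyclic ring contraction built from established reaction types; it sets out from aldehyde 22 and returns at ketone 32. Reformatsky addition of tert-butyl bromoacetate (Zn, THF) would give tert-butyl β-hydroxy ester F1, Dess–Martin oxidation would give tert-butyl β-keto ester F2, and HF·pyridine would free the C17 hydroxyl to give alcohol F3. Heating F3 in toluene at high dilution would release tert-butanol and generate the acylketene, which the C17 hydroxyl captures to give the 18-membered β-keto lactone F4 (acylketene macrolactonisation). Further heating (xylene, 140 °C) should bring about the Carroll rearrangement: a [3,3]-sigmatropic shift of the enol of this allyl β-keto ester joins C2 to C1 on the face anti to the C14 substituent, moves the alkene to C15=C17 and, after loss of CO2 from β-keto acid 31, gives ketone 32, from which steps 21 and 22 follow unchanged.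

Step 11. Discrimination between the anti and syn adducts may be insufficient with the α-branched enal, so that the C13 configuration is set wrongly in part of the material. The fallback corrects C13 by inversion instead of relying on the catalyst for it; it sets out from 9 and 17 by way of the co-formed isomer and returns at 19. The syn (13R,14R) adduct F5 would be separated and subjected to Mitsunobu inversion (chloroacetic acid, PPh3, diisopropyl azodicarboxylate, toluene, 0 °C) to give the (13S)-chloroacetate F6, and brief methanolysis (K2CO3, MeOH, 0 °C) would deliver anti adduct 19.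

Step 21. Hydride delivery may show poor facial selectivity if the catalyst is mismatched with the conformational preference of the 14-membered ring. The fallback gives up reagent control for substrate control with recycling; it sets out from ketone 32 and returns at 33. Luche reduction (NaBH4, CeCl3·7H2O, MeOH, −78 °C) would give 33 together with its (3R)-epimer F7; the two would be separated by chromatography, and F7 would be oxidised back to 32 with Dess–Martin periodinane and reduced again, so that the material converges on 33.

**Further compounds**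

F1 | step 19 | tert-butyl β-hydroxy ester (tert-butyl analogue of 25, C3 epimers) | CC(C)(C)[Si](C)(C)OCC1=C[C@H]([C@@H](O[Si](C)(C)C(C)(C)C)/C(C)=C/CC/C(C)=C/CC[C@@]2(C(O)CC(=O)OC(C)(C)C)COC(C)(C)O2)OC1=O
F2 | step 19 | tert-butyl β-keto ester (tert-butyl analogue of 26) | CC(C)(C)[Si](C)(C)OCC1=C[C@H]([C@@H](O[Si](C)(C)C(C)(C)C)/C(C)=C/CC/C(C)=C/CC[C@@]2(C(=O)CC(=O)OC(C)(C)C)COC(C)(C)O2)OC1=O
F3 | step 19 | C17 alcohol of the tert-butyl β-keto ester | OCC1=C[C@H]([C@@H](O[Si](C)(C)C(C)(C)C)/C(C)=C/CC/C(C)=C/CC[C@@]2(C(=O)CC(=O)OC(C)(C)C)COC(C)(C)O2)OC1=O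
F4 | step 19 | 18-membered β-keto lactone (ester between C17–O and the C2 carboxyl) | O=C1CC(=O)[C@@]2(COC(C)(C)O2)CC/C=C(\C)CC/C=C(\C)[C@H](O[Si](C)(C)C(C)(C)C)[C@@H]3OC(=O)C(=C3)CO1
F5 | step 11 | syn aldol adduct (13R,14R), C13 epimer of 19 | CC(C)(C)[Si](C)(C)OCC1=C[C@H]([C@H](O)/C(C)=C/CC/C(C)=C/CC[C@@]2(COCc3ccc(OC)cc3)COC(C)(C)O2)OC1=O
F6 | step 11 | (13S)-chloroacetate of 19 | CC(C)(C)[Si](C)(C)OCC1=C[C@H]([C@@H](OC(=O)CCl)/C(C)=C/CC/C(C)=C/CC[C@@]2(COCc3ccc(OC)cc3)COC(C)(C)O2)OC1=O
F7 | step 21 | (3R)-epimer of 33 | C=C1C(=O)O[C@@H]2[C@@H]1C[C@@H](O)[C@@]3(COC(C)(C)O3)CC/C=C(\C)CC/C=C(\C)[C@@H]2O[Si](C)(C)C(C)(C)C
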